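**Retrosynthetic overview**
1. Target 20 comes from 19 by one hydrogenation (benzyl ester, C11=C12 and C16=C17 from the exo face); ring D is closed by a 5-exo Heck reaction (C13–C16) of an α-iodo vinyl ketone on C8.
2. Ring C comes from a Diels–Alder reaction of butadiene (C9–C11, C8–C14) with the spiro 3-acetyl-α,β-unsaturated δ-lactone 13; C10 sets the face.
3. The lactone ring and the C10 quaternary centre come from an epoxide-triggered radical 6-endo closure (C9–C10) onto a tethered ethoxymethylene acetoacetate, the new step, which also delivers C1–OAc.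
4. The key bonds are C–O bonds made before any ring-forming C–C bond: the lactone C20–O–C7 ester (allylic oxidation, then O-acetoacetylation) serves as the tether, and the C1–O bond (cis-epoxidation) serves as the radical trigger and stereocontrol element.
5. Ring A comes from geranic acid (cyclisation, resolution at C5). Ring order: A, lactone, C, D.

Assumptions: locants C1–C20 are the kaurane-type numbers of the target; in step 2 the (R)-amine is written as the antipode whose salt with the (R)-acid is the less soluble one (a test crystallisation decides; otherwise the (S)-amine is used).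

**Step 1**
Reactants: 1 geranic acid
Product: 2 (±)-α-cyclogeranic acid
Conditions: 85% H3PO4, toluene, 100 °C
Reagents that add atoms: none
Why: Brønsted-acid cation–olefin cyclisation; the tertiary cation is captured by the enoate alkene and loses a ring proton to give the α (endocyclic) isomer.

**Step 2**
Reactants: 2 (±)-α-cyclogeranic acid
Product: 3 (R)-1-phenylethylammonium (R)-α-cyclogeranate
Conditions: (R)-1-phenylethylamine (0.55 equiv), acetone, recrystallise to constant rotation
Reagents that add atoms: (R)-1-phenylethylamine, C[C@@H](N)c1ccccc1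
Why: classical resolution through diastereomeric salts; the C5 centre (R) fixed here is the only source of absolute configuration in the route.

**Step 3**
Reactants: 3 (R)-1-phenylethylammonium (R)-α-cyclogeranate
Product: 5 benzyl (R)-α-cyclogeranate, via (R)-α-cyclogeranic acid 4 (not isolated)
Conditions: 1 M HCl/Et2O wash; then BnBr, KHCO3, DMF, 25 °C
Reagents that add atoms: benzyl bromide, BrCc1ccccc1
Why: carboxylate O-alkylation (SN2) under bicarbonate, which neither epimerises C5 nor conjugates the β,γ-alkene; the benzyl ester is chosen because it falls off in the final hydrogenation.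

**Step 4**
Reactants: 5 benzyl (R)-α-cyclogeranate
Product: 6 C20 allylic alcohol
Conditions: SeO2 (0.5 equiv), t-BuOOH (2.5 equiv), CH2Cl2, 25 °C
Reagents that add atoms: selenium dioxide, O=[Se]=O (delivers the oxygen atom; re-formed by tert-butyl hydroperoxide, CC(C)(C)OO)
Why: Riley allylic oxidation; the ene reaction at C1 takes hydrogen from the C20 methyl rather than from the tertiary, shielded C5–H, and the [2,3]-shift puts oxygen on C20 and restores the C1=C10 alkene.

**Step 5**
Reactants: 6 C20 allylic alcohol; 7 diketene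
Product: 8 C20 acetoacetate
Conditions: DMAP (5 mol %), CH2Cl2, 0 to 25 °C
Reagents that add atoms: none
Why: nucleophile-catalysed O-acylation by ring opening of diketene; this C20–O–C7 bond is the lactone C–O bond of the target and the tether for step 8, and it is made cold to avoid a Carroll rearrangement.

**Step 6**
Reactants: 8 C20 acetoacetate; 9 triethyl orthoformate
Product: 10 ethoxymethylene acetoacetate
Conditions: HC(OEt)3 (3 equiv), Ac2O (3 equiv), 100 °C
Reagents that add atoms: none
Why: Claisen-type condensation of the active methylene with the orthoformate; it installs C9 as an acceptor carbon that carries its own leaving group.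

**Step 7**
Reactants: 10 ethoxymethylene acetoacetate
Product: 11 C1,C10 cis-epoxide
Conditions: mCPBA (1.2 equiv), NaHCO3, CH2Cl2, 0 °C
Reagents that add atoms: meta-chloroperbenzoic acid, OOC(=O)c1cccc(Cl)c1
Why: Prilezhaev epoxidation of the only electron-rich alkene; the peracid is expected to come anti to the pseudoaxial C4 methyl, that is syn to the pseudoaxial C5 ester, as α-ionone-type rings are recalled to behave, which sets C1–O cis to C6.

**Step 8**
Reactants: 11 C1,C10 cis-epoxide
Product: 13 spiro acetyl dihydropyranone acetate, via titanium alkoxide 12 (not isolated)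
Conditions: Cp2TiCl2 (20 mol %), Mn powder (2 equiv), Ac2O (3 equiv), 2,4,6-collidine (1 equiv), THF, 25 °C, slow addition of 11
Reagents that add atoms: acetic anhydride, CC(=O)OC(C)=O
Why: Proposed new method: titanocene-catalysed epoxide-triggered radical spiro-alkenylation with anhydride turnover. Cp2TiCl (trivalent titanium, from Cp2TiCl2 and Mn) opens the oxirane at the tertiary carbon to give the C10 radical with C1–O–Ti; the radical closes 6-endo onto the ethoxymethylene carbon C9 from the face anti to the C1–O–Ti and C5 ester groups (equatorial attack away from the axial C4 methyl), so C20 ends cis to both and C10 is set; a second Cp2TiCl reduces the 1,3-dicarbonyl radical at C8 to its titanium enolate, which expels ethoxide (E1cB) to give the C8=C9 alkene; Ac2O then cleaves both Ti–O bonds (C1–OAc formed, EtOAc released) so that Mn can return the tetravalent titanium acetate to Cp2TiCl. The closest known chemistry is the Nugent–RajanBabu/Gansäuer reductive epoxide opening with Giese addition to acrylates; to my knowledge it has not been run as an addition–elimination onto an alkoxymethylene 1,3-dicarbonyl or turned over by an anhydride.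

**Step 9**
Reactants: 13 spiro acetyl dihydropyranone acetate; 14 buta-1,3-diene
Product: 15 cis-fused Diels–Alder adduct
Conditions: buta-1,3-diene (10 equiv), ZnCl2 (1.2 equiv), CH2Cl2, sealed tube, 0 to 25 °C
Reagents that add atoms: none
Why: Lewis-acid Diels–Alder reaction on a chelated 2-acyl enoate (this class adds dienes even next to a quaternary carbon); suprafacial addition gives C11 and C14 cis with the acetyl cis to H9, and the diene comes anti to the larger C10 branch (C5, ester-bearing and next to CMe2), which sets C9 and C8.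

**Step 10**
Reactants: 15 cis-fused Diels–Alder adduct
Product: 17 vinyl ketone, via Mannich base 16 (not isolated)
Conditions: (CH2O)n (5 equiv), i-Pr2NH·CF3CO2H (1 equiv), THF, 65 °C
Reagents that add atoms: paraformaldehyde (formaldehyde), C=O
Why: Mannich condensation and β-elimination (α-methylenation); the acetyl methyl is the only enolisable ketone position because C8 is quaternary.

**Step 11**
Reactants: 17 vinyl ketone
Product: 18 α-iodo vinyl ketone
Conditions: I2 (2 equiv), pyridine/CH2Cl2 1:1, 0 to 25 °C
Reagents that add atoms: iodine, II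
Why: α-iodination of an enone by pyridine conjugate addition, enolate iodination and elimination (Baylis–Hillman-type sequence); the isolated ring alkene is not touched.

**Step 12**
Reactants: 18 α-iodo vinyl ketone
Product: 19 tetracyclic diene benzyl ester
Conditions: Pd(OAc)2 (10 mol %), PPh3 (20 mol %), Ag2CO3 (1.5 equiv), MeCN, 70 °C
Reagents that add atoms: none
Why: intramolecular Mizoroki–Heck reaction; zerovalent palladium inserts into C16–I, 5-exo syn-carbopalladation of C12=C13 from the acyl face (cis to H9) closes ring D and sets C13, and the only syn β-hydrogen is on C11, so the alkene ends at C11=C12.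

**Step 13**
Reactants: 19 tetracyclic diene benzyl ester
Product: 20 CNP0161834.1
Conditions: H2 (1 atm), 10% Pd/C, EtOAc, 25 °C
Reagents that add atoms: none
Why: heterogeneous hydrogenation and hydrogenolysis; hydrogen adds to the exocyclic C16=C17 enone from the open exo face, which puts the methyl endo (16R), and the same step saturates C11=C12 and cleaves the benzyl ester.

**Compound list**
1 | geranic acid, (2E)-3,7-dimethylocta-2,6-dienoic acid | CC(C)=CCC/C(C)=C/C(=O)O | starting material
2 | (±)-α-cyclogeranic acid, 2,6,6-trimethylcyclohex-2-ene-1-carboxylic acid | CC1=CCCC(C)(C)C1C(=O)O | intermediate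
3 | (R)-1-phenylethylammonium (1R)-2,6,6-trimethylcyclohex-2-ene-1-carboxylate | C1CC(C)(C)[C@@H](C(=O)[O-])C(C)=C1.C[C@@H]([NH3+])c1ccccc1 | intermediate
4 | (R)-α-cyclogeranic acid, (1R)-2,6,6-trimethylcyclohex-2-ene-1-carboxylic acid | C1CC(C)(C)[C@@H](C(=O)O)C(C)=C1 | intermediate
5 | benzyl (1R)-2,6,6-trimethylcyclohex-2-ene-1-carboxylate | C1CC(C)(C)[C@@H](C(=O)OCc2ccccc2)C(C)=C1 | intermediate
6 | benzyl (1R)-2-(hydroxymethyl)-6,6-dimethylcyclohex-2-ene-1-carboxylate (C20 alcohol) | C1CC(C)(C)[C@@H](C(=O)OCc2ccccc2)C(CO)=C1 | intermediate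
7 | diketene, 4-methylideneoxetan-2-one | C=C1CC(=O)O1 | starting material
8 | benzyl (1R)-6,6-dimethyl-2-[(3-oxobutanoyloxy)methyl]cyclohex-2-ene-1-carboxylate | C1CC(C)(C)[C@@H](C(=O)OCc2ccccc2)C(COC(=O)CC(C)=O)=C1 | intermediate
9 | triethyl orthoformate | CCOC(OCC)OCC | starting material
10 | benzyl (1R)-2-{[(2-acetyl-3-ethoxyprop-2-enoyl)oxy]methyl}-6,6-dimethylcyclohex-2-ene-1-carboxylate (E/Z mixture) | C1CC(C)(C)[C@@H](C(=O)OCc2ccccc2)C(COC(=O)C(=COCC)C(C)=O)=C1 | intermediate
11 | C1,C10-epoxide of 10, oxirane oxygen on the same ring face as the C5 benzyl ester | CCOC=C(C(C)=O)C(=O)OC[C@]12O[C@H]1CCC(C)(C)[C@H]2C(=O)OCc1ccccc1 | intermediate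
12 | C1 titanium alkoxide of the spiro lactone (SMILES drawn as the free C1 alcohol): ring A spiro at C10 to 3-acetyl-5,6-dihydro-2H-pyran-2-one; C1–O, C20 and C5 ester all cis, C9 trans | O[C@H]1CCC(C)(C)[C@@H](C(=O)OCc3ccccc3)[C@@]12COC(=O)C(C(C)=O)=C2 | intermediate
13 | C1 acetate of 12: ring A (C1–OAc, C4 gem-dimethyl, C5–CO2Bn) spiro at C10 to the lactone C20H2–O–C7(=O)–C8(Ac)=C9H; OAc, C20 and CO2Bn cis, C9 trans | CC(=O)O[C@H]1CCC(C)(C)[C@@H](C(=O)OCc3ccccc3)[C@@]12COC(=O)C(C(C)=O)=C2 | intermediate
14 | buta-1,3-diene | C=CC=C | starting material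
15 | Diels–Alder adduct: ring C cyclohexene (C12=C13) cis-fused to the lactone at C8–C9; C11 and C14 on the face anti to C5; C8 acetyl cis to H9 | CC(=O)O[C@H]1CCC(C)(C)[C@@H](C(=O)OCc4ccccc4)[C@@]12COC(=O)[C@@]3(C(C)=O)CC=CC[C@H]32 | intermediate
16 | Mannich base of 15: C8–C(=O)CH2CH2N(i-Pr)2 | CC(=O)O[C@H]1CCC(C)(C)[C@@H](C(=O)OCc4ccccc4)[C@@]12COC(=O)[C@@]3(C(=O)CCN(C(C)C)C(C)C)CC=CC[C@H]32 | intermediate
17 | vinyl ketone: C8–C(=O)CH=CH2 (C15, C16, C17) | CC(=O)O[C@H]1CCC(C)(C)[C@@H](C(=O)OCc4ccccc4)[C@@]12COC(=O)[C@@]3(C(=O)C=C)CC=CC[C@H]32 | intermediate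
18 | α-iodo vinyl ketone: C8–C(=O)C(I)=CH2 | CC(=O)O[C@H]1CCC(C)(C)[C@@H](C(=O)OCc4ccccc4)[C@@]12COC(=O)[C@@]3(C(=O)C(I)=C)CC=CC[C@H]32 | intermediate
19 | benzyl ester of the 11,12-didehydro-16-methylidene analogue of the target (bicyclo[3.2.1]octene rings C and D closed; all ring stereocentres as in the target) | CC(=O)O[C@H]1CCC(C)(C)[C@@H](C(=O)OCc4ccccc4)[C@@]12COC(=O)[C@@]13C[C@@H](C=C[C@H]12)C(=C)C3=O | intermediate
20 | CNP0161834.1: (1S,5R,8S,9S,10S,13R,16R)-1-acetoxy-16-methyl-15-oxo-6,7-seco-kauran-7,20-olid-6-oic acid (kaurane-type locants) | CC(=O)O[C@H]1CCC(C)(C)[C@@H](C(=O)O)[C@@]12COC(=O)[C@@]13C[C@@H](CC[C@H]12)[C@@H](C)C3=O | target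

**Step count and risks**
Total steps: 13. Longest linear sequence: 13 (from geranic acid 1).

Steps most likely to fail:

1. Step 8 (the new method). The catalytic cycle may stall at the titanium enolate, or the tertiary radical may be lost to allylic alcohol before it cyclises. The fallback uses known chemistry, sets out from 6 and comes back at 13. Alcohol 6 is esterified with acryloyl chloride and Et3N to the acrylate F1, and mCPBA gives the cis-epoxy acrylate F2. Stoichiometric Cp2TiCl (from Cp2TiCl2 and Zn, THF) then opens the epoxide and the C10 radical closes onto the tethered acrylate in the usual reductive Giese manner, giving the saturated hydroxy spirolactone F3. Ac2O and pyridine give the C1 acetate F4. The lactone enolate (LiHMDS, THF, −78 °C) is C-acetylated with N-acetylimidazole to the 3-acetyl lactone F5, and PhSeCl with pyridine gives the C8 selenide F6. H2O2 then effects selenoxide elimination to 13.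

2. Step 12 (Heck closure of a bridged ring). Slow insertion could give reduction or 6-exo closure to a bicyclo[2.2.2]octane. The fallback sets out from 18 and comes back at 20. Bu3SnH and AIBN (benzene, 80 °C, syringe pump) generate the α-keto vinyl radical, which cyclises 5-exo onto C13 and is reduced at C12 to the 11,12-saturated methylidene ketone F7. The conditions of step 13 then hydrogenate the enone from the exo face and cleave the benzyl ester to give 20.

3. Step 4 (Riley oxidation). Oxidation at C5–H, over-oxidation to the enal or low conversion are possible. The fallback sets out from 5 and comes back at 6. mCPBA gives the cis-epoxide F8. Titanocene-catalysed epoxide isomerisation (Cp2TiCl2 cat., Mn, collidine hydrochloride) gives the exocyclic allylic alcohol F9 (C1–OH, C10=C20). Ac2O gives the secondary allylic acetate F10, and PdCl2(MeCN)2 catalyses the 1,3-acetoxy shift to the primary allylic acetate F11 (C20–OAc, C1=C10). Brief K2CO3/MeOH at 0 °C frees 6.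

**Further compounds**
F1 | step 8 | benzyl (1R)-2-[(acryloyloxy)methyl]-6,6-dimethylcyclohex-2-ene-1-carboxylate | C1CC(C)(C)[C@@H](C(=O)OCc2ccccc2)C(COC(=O)C=C)=C1
F2 | step 8 | C1,C10 cis-epoxide of F1 (oxirane oxygen cis to the C5 ester) | C=CC(=O)OC[C@]12O[C@H]1CCC(C)(C)[C@H]2C(=O)OCc1ccccc1
F3 | step 8 | saturated C1-hydroxy spiro δ-lactone (C8 and C9 both CH2; C1–OH, C20 and ester cis) | O[C@H]1CCC(C)(C)[C@@H](C(=O)OCc3ccccc3)[C@@]12COC(=O)CC2
F4 | step 8 | C1 acetate of F3 | CC(=O)O[C@H]1CCC(C)(C)[C@@H](C(=O)OCc3ccccc3)[C@@]12COC(=O)CC2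
F5 | step 8 | 3-acetyl lactone (acetyl on C8, C8 epimers) | CC(=O)O[C@H]1CCC(C)(C)[C@@H](C(=O)OCc3ccccc3)[C@@]12COC(=O)C(C(C)=O)C2
F6 | step 8 | C8 phenylselanyl derivative of F5 | CC(=O)O[C@H]1CCC(C)(C)[C@@H](C(=O)OCc3ccccc3)[C@@]12COC(=O)C([Se]c3ccccc3)(C(C)=O)C2
F7 | step 12 | benzyl ester of the 16-methylidene analogue of the target (C11–C12 saturated) | CC(=O)O[C@H]1CCC(C)(C)[C@@H](C(=O)OCc4ccccc4)[C@@]12COC(=O)[C@@]13C[C@@H](CC[C@H]12)C(=C)C3=O
F8 | step 4 | C1,C10 cis-epoxide of 5 (C20 methyl) | C[C@]12O[C@H]1CCC(C)(C)[C@H]2C(=O)OCc1ccccc1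
F9 | step 4 | benzyl 3-hydroxy-6,6-dimethyl-2-methylidenecyclohexane-1-carboxylate (C1–OH cis to the ester) | O[C@H]1CCC(C)(C)[C@@H](C(=O)OCc2ccccc2)C1=C
F10 | step 4 | acetate of F9 | CC(=O)O[C@H]1CCC(C)(C)[C@@H](C(=O)OCc2ccccc2)C1=C
F11 | step 4 | benzyl (1R)-2-(acetoxymethyl)-6,6-dimethylcyclohex-2-ene-1-carboxylate | C1CC(C)(C)[C@@H](C(=O)OCc2ccccc2)C(COC(C)=O)=C1
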